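Ring B is disconnected at C5–C6 and C9–C10 (eudesmane numbering). C6–C7–C8–C9 with the C8 oxygen is a 2-oxydiene retron, and because the C8 and C11 oxygens are 1,3-related through C7, one di-tert-butylsilylene bridge can tie them into a ring that locks the diene s-cis. A chiral Lewis acid catalysed Diels–Alder reaction of this exocyclic diene with 3-methylcyclohex-2-enone closes ring B, creates the C10 quaternary centre and delivers the whole oxygenated side chain at once. The ring A ketone (C4) then sets the trans ring fusion by epimerisation and is turned into the C3=C4 alkene, whose α-face dihydroxylation sets C3 and C4 before esterification.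

Key step: step 4

Remark: eudesmane numbering is used for all bicyclic compounds (ring A = C1–C5 and C10; ring B = C5–C10; C11 = carbinol carbon on C7; C14 = methyl on C10; C15 = methyl on C4; β = the face of the C10 methyl).
Remark: compounds 1, 3, 6 and 15 are taken as commercial.
Assumption: in step 4 the (S)-catalyst is assigned from the α-C–H···O binding model known for cyclohex-2-enone; were the sense of induction the opposite, the (R)-catalyst would be used with no other change.

Step 1
Reactants: 1 2-methylbut-3-yn-2-ol
Product: 2 2-methyl-3-(tributylstannyl)but-3-en-2-ol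
Conditions: Bu3SnH, Mo(CO)3(CNt-Bu)3 (2 mol%), hydroquinone (cat.), THF, 55 °C
Reagents that add atoms: tributyltin hydride, CCCC[SnH](CCCC)CCCC
Why: Molybdenum-catalysed α-selective (Markovnikov) hydrostannation of a terminal propargylic alcohol should place tin on the internal carbon and give the 1,1-disubstituted vinylstannane; no stereocentre is formed.

Step 2
Reactants: 2 2-methyl-3-(tributylstannyl)but-3-en-2-ol; 3 acetyl chloride
Product: 4 3-(2-hydroxypropan-2-yl)but-3-en-2-one
Conditions: [Pd(C3H5)Cl]2 (1 mol%), MeCN, 0 °C to rt
Reagents that add atoms: none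
Why: Stille acylation of the vinylstannane with the acid chloride should give the α-methylene β-hydroxy ketone directly, the hindered tertiary alcohol not competing for the acid chloride; no stereocentre is formed.

Step 3
Reactants: 4 3-(2-hydroxypropan-2-yl)but-3-en-2-one
Product: 5 2,2-di-tert-butyl-4,4-dimethyl-5,6-dimethylidene-1,3,2-dioxasilinane
Conditions: t-Bu2Si(OTf)2, Et3N, CH2Cl2, 0 °C
Reagents that add atoms: di-tert-butylsilyl bis(trifluoromethanesulfonate), CC(C)(C)[Si](OS(=O)(=O)C(F)(F)F)(OS(=O)(=O)C(F)(F)F)C(C)(C)C
Why: Silyl enol ether formation with a silyl triflate and amine base: one Si–OTf silylates the tertiary alcohol and the other traps the enol of the methyl ketone (C7 carries no hydrogen, so enolisation can only go towards the methyl group), which should close the six-membered cyclic silyl dienol ether with both alkenes exocyclic and s-cis; no stereocentre is formed.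

Step 4
Reactants: 5 2,2-di-tert-butyl-4,4-dimethyl-5,6-dimethylidene-1,3,2-dioxasilinane; 6 3-methylcyclohex-2-en-1-one
Product: 7 (5S,10R)-8,11-(di-tert-butylsilanediyldioxy)-15-noreudesm-7-en-4-one (cis-fused: 5β-H and 10β-CH3)
Conditions: (S)-oxazaborolidine·AlBr3 complex C24H24BNO·AlBr3 [(S)-1-(2-methylphenyl)-3,3-diphenyltetrahydro-1H,3H-pyrrolo[1,2-c][1,3,2]oxazaborole activated with AlBr3] (20 mol%), CH2Cl2, −40 to −20 °C
Reagents that add atoms: none
Why: Proposed new method: the AlBr3-activated oxazaborolidine binds the C4 carbonyl oxygen of 6 on the side of the C5–H (α-C–H···O contact) and lowers the LUMO, so that the s-cis-locked, electron-rich diene 5 adds in an asynchronous [4+2] process (in the stepwise limit a Mukaiyama–Michael addition of C9 to C10 followed by closure of the C5 enolate onto C6) that regenerates the silyl enol ether; the closest known reactions are the AlBr3/AlMe3-promoted Diels–Alder addition of 2-silyloxydienes to 3-methylcyclohex-2-enone and the oxazaborolidine·AlBr3-catalysed enantioselective Diels–Alder addition of 2-silyloxydienes to cyclohex-2-enone, which are merged here. Ring B closes as a six-membered carbocycle in the suprafacial [4+2] mode (6-endo-trig if the second bond forms stepwise). C10 is set by the catalyst, whose phenyl group should shield the Re face at the β-carbon so that C9 bonds to the Si (α) face, and C5 follows from cis addition across the ring alkene (5-H cis to the C10 methyl, corrected in step 5). Regioselectivity (C9 to C10 and C6 to C5) is needed and is secured by the enol ether polarisation of the diene, whose nucleophilic terminus C9 is matched with the β-carbon of the enone; enantioface selectivity is needed and rests on the catalyst; endo/exo selectivity is irrelevant because both diene termini are unsubstituted. The silicon bridge compensates for the hindered β,β-disubstituted dienophile by locking the diene s-cis and keeps the tertiary allylic C11 oxygen tethered, so that reversible ionisation at C11 returns the same compound.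

Step 5
Reactants: 7 (5S,10R)-8,11-(di-tert-butylsilanediyldioxy)-15-noreudesm-7-en-4-one
Product: 8 (5R,10R)-8,11-(di-tert-butylsilanediyldioxy)-15-noreudesm-7-en-4-one (trans-fused: 5α-H and 10β-CH3)
Conditions: DBU (0.5 equiv), toluene, 80 °C
Reagents that add atoms: none
Why: Base-mediated epimerisation through the C4 enolate should convert the cis-fused ketone into the trans-fused isomer, expected to be the more stable one because the angular methyl keeps only one 1,3-diaxial contact; C5 is thereby set under thermodynamic control and C10 is untouched.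

Step 6
Reactants: 8 (5R,10R)-8,11-(di-tert-butylsilanediyldioxy)-15-noreudesm-7-en-4-one
Product: 10 (5R,10R)-8,11-(di-tert-butylsilanediyldioxy)-15-noreudesma-3,7-dien-4-yl trifluoromethanesulfonate, via lithium enolate 9 (not isolated)
Conditions: LiN(i-Pr)2, THF, −78 °C; then PhNTf2, −78 to 0 °C
Reagents that add atoms: N-phenylbis(trifluoromethanesulfonimide), O=S(=O)(N(c1ccccc1)S(=O)(=O)C(F)(F)F)C(F)(F)F
Why: Kinetic deprotonation at the less hindered C3 methylene, not at the ring-fusion C5–H, followed by O-triflation (enol triflate formation) should give the Δ3 enol triflate regioselectively and leave C5 untouched.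

Step 7
Reactants: 10 (5R,10R)-8,11-(di-tert-butylsilanediyldioxy)-15-noreudesma-3,7-dien-4-yl trifluoromethanesulfonate
Product: 11 (5R,10R)-8,11-(di-tert-butylsilanediyldioxy)eudesma-3,7-diene
Conditions: MeMgBr, Fe(acac)3 (5 mol%), THF/NMP, −30 to 0 °C
Reagents that add atoms: methylmagnesium bromide, C[Mg]Br
Why: Iron-catalysed cross-coupling of the alkenyl triflate with the methyl Grignard reagent should install C15 on C4 with the C3=C4 alkene in place, the hindered silyl enol ether being inert at low temperature; no stereocentre is affected.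

Step 8
Reactants: 11 (5R,10R)-8,11-(di-tert-butylsilanediyldioxy)eudesma-3,7-diene
Product: 13 (5R,10R)-11-hydroxyeudesma-3,6-dien-8-one, via acetoxysilyl ether 12 (not isolated)
Conditions: Pd(OAc)2 (1.2 equiv), MeCN, 40 °C; then Bu4NF, AcOH, THF, rt
Reagents that add atoms: none
Why: Saegusa–Ito oxidation: palladium diacetate should convert the silyl enol ether into a C7-bound palladium enolate whose only β-hydrogens are on C6 (C11 is quaternary), so β-hydride elimination gives the C6=C7 enone, and buffered fluoride then removes silicon from O11; no stereocentre is affected.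

Step 9
Reactants: 13 (5R,10R)-11-hydroxyeudesma-3,6-dien-8-one
Product: 14 (3R,4S,5R,10R)-3,4,11-trihydroxyeudesm-6-en-8-one (3α-OH; 4α-OH; 4β-CH3)
Conditions: K2OsO4·2H2O (2 mol%), NMO, acetone/H2O (4:1), 0 °C to rt
Reagents that add atoms: N-methylmorpholine N-oxide, C[N+]1([O-])CCOCC1; water, O
Why: Upjohn dihydroxylation: osmium tetroxide should add syn to the electron-rich trisubstituted C3=C4 alkene in preference to the electron-poor hindered enone alkene, and from the α face, anti to the axial 10β-methyl that screens the β face, which sets C3 (α-OH) and C4 (α-OH, β-CH3) together.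

Step 10
Reactants: 15 (E)-2-methylbut-2-en-1-ol
Product: 16 [(2R,3R)-2,3-dimethyloxiran-2-yl]methanol
Conditions: t-BuOOH, Ti(Oi-Pr)4 (10 mol%), D-(−)-diethyl tartrate (12 mol%), 4 Å molecular sieves, CH2Cl2, −20 °C
Reagents that add atoms: tert-butyl hydroperoxide, CC(C)(C)OO
Why: Sharpless asymmetric epoxidation of the (E)-allylic alcohol with the D-(−)-tartrate ligand should deliver oxygen to the face that gives the (2R,3R)-epoxy alcohol, the cis relationship of the two methyl groups following from the E geometry.

Step 11
Reactants: 16 [(2R,3R)-2,3-dimethyloxiran-2-yl]methanol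
Product: 18 (2S,3R)-2,3-dimethyloxirane-2-carboxylic acid, via epoxy aldehyde 17 (not isolated)
Conditions: TEMPO (10 mol%), PhI(OAc)2 (2.2 equiv), MeCN/H2O (1:1), rt
Reagents that add atoms: water, O
Why: TEMPO/PhI(OAc)2 oxidation in aqueous acetonitrile should take the primary alcohol through the aldehyde hydrate to the acid under near-neutral conditions that leave the epoxide and both stereocentres intact (the C2 descriptor changes from R to S only through the change in substituent priority).

Step 12
Reactants: 14 (3R,4S,5R,10R)-3,4,11-trihydroxyeudesm-6-en-8-one; 18 (2S,3R)-2,3-dimethyloxirane-2-carboxylic acid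
Product: 20 (3R,4S,5R,10R)-4,11-dihydroxy-8-oxoeudesm-6-en-3-yl (2S,3R)-2,3-dimethyloxirane-2-carboxylate (CNP0272928.1), via mixed anhydride 19 (not isolated)
Conditions: 2,4,6-trichlorobenzoyl chloride, Et3N, THF, 0 °C; then 14, DMAP, toluene, rt to 40 °C
Reagents that add atoms: none
Why: Yamaguchi esterification: the DMAP-activated mixed anhydride should acylate the only secondary hydroxyl (C3–OH) while the tertiary C4 and C11 hydroxyls do not react; no stereocentre is formed or changed.

Compound list
1 | 2-methylbut-3-yn-2-ol | CC(C)(O)C#C | starting material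
2 | 2-methyl-3-(tributylstannyl)but-3-en-2-ol | CC(C)(O)C(=C)[Sn](CCCC)(CCCC)CCCC | intermediate
3 | acetyl chloride | CC(Cl)=O | starting material
4 | 3-(2-hydroxypropan-2-yl)but-3-en-2-one | CC(=O)C(=C)C(C)(C)O | intermediate
5 | 2,2-di-tert-butyl-4,4-dimethyl-5,6-dimethylidene-1,3,2-dioxasilinane | C=C1O[Si](C(C)(C)C)(C(C)(C)C)OC(C)(C)C1=C | intermediate
6 | 3-methylcyclohex-2-en-1-one | CC1=CC(=O)CCC1 | starting material
7 | (5S,10R)-8,11-(di-tert-butylsilanediyldioxy)-15-noreudesm-7-en-4-one (cis-fused) | C1CC[C@]2(C)CC3=C(C[C@@H]2C1=O)C(C)(C)O[Si](C(C)(C)C)(C(C)(C)C)O3 | intermediate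
8 | (5R,10R)-8,11-(di-tert-butylsilanediyldioxy)-15-noreudesm-7-en-4-one (trans-fused) | C1CC[C@]2(C)CC3=C(C[C@H]2C1=O)C(C)(C)O[Si](C(C)(C)C)(C(C)(C)C)O3 | intermediate
9 | lithium (5R,10R)-8,11-(di-tert-butylsilanediyldioxy)-15-noreudesma-3,7-dien-4-olate | C1CC[C@]2(C)CC3=C(C[C@H]2C(O[Li])=1)C(C)(C)O[Si](C(C)(C)C)(C(C)(C)C)O3 | intermediate
10 | (5R,10R)-8,11-(di-tert-butylsilanediyldioxy)-15-noreudesma-3,7-dien-4-yl trifluoromethanesulfonate | C1CC[C@]2(C)CC3=C(C[C@H]2C(OS(=O)(=O)C(F)(F)F)=1)C(C)(C)O[Si](C(C)(C)C)(C(C)(C)C)O3 | intermediate
11 | (5R,10R)-8,11-(di-tert-butylsilanediyldioxy)eudesma-3,7-diene | C1CC[C@]2(C)CC3=C(C[C@H]2C(C)=1)C(C)(C)O[Si](C(C)(C)C)(C(C)(C)C)O3 | intermediate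
12 | (5R,10R)-11-{[acetoxy(di-tert-butyl)silyl]oxy}eudesma-3,6-dien-8-one | C1CC[C@]2(C)CC(=O)C(C(C)(C)O[Si](OC(C)=O)(C(C)(C)C)C(C)(C)C)=C[C@H]2C(C)=1 | intermediate
13 | (5R,10R)-11-hydroxyeudesma-3,6-dien-8-one | C1CC[C@]2(C)CC(=O)C(C(C)(C)O)=C[C@H]2C(C)=1 | intermediate
14 | (3R,4S,5R,10R)-3,4,11-trihydroxyeudesm-6-en-8-one | O[C@@H]1CC[C@]2(C)CC(=O)C(C(C)(C)O)=C[C@H]2[C@]1(C)O | intermediate
15 | (E)-2-methylbut-2-en-1-ol | C/C=C(\C)CO | starting material
16 | [(2R,3R)-2,3-dimethyloxiran-2-yl]methanol | C[C@H]1O[C@]1(C)CO | intermediate
17 | (2S,3R)-2,3-dimethyloxirane-2-carbaldehyde | C[C@H]1O[C@]1(C)C=O | intermediate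
18 | (2S,3R)-2,3-dimethyloxirane-2-carboxylic acid | C[C@H]1O[C@]1(C)C(=O)O | intermediate
19 | (2S,3R)-2,3-dimethyloxirane-2-carboxylic 2,4,6-trichlorobenzoic anhydride | C[C@H]1O[C@]1(C)C(=O)OC(=O)c1c(Cl)cc(Cl)cc1Cl | intermediate
20 | (3R,4S,5R,10R)-4,11-dihydroxy-8-oxoeudesm-6-en-3-yl (2S,3R)-2,3-dimethyloxirane-2-carboxylate | C[C@H]1O[C@]1(C)C(=O)O[C@@H]1CC[C@]2(C)CC(=O)C(C(C)(C)O)=C[C@H]2[C@]1(C)O | target

Total step count: 12. Longest linear sequence: 10 steps (steps 1 to 9, then step 12).

Steps most likely to fail

Step 4 (labelled step). The chiral Lewis acid may turn over too slowly with the hindered β,β-disubstituted enone, may ionise or oligomerise the diene, may stop after the first C–C bond, or may discriminate the enone faces poorly. The fallback uses known chemistry and replaces catalyst control by resolution. It sets out from 5 and 6, which are combined under the achiral mixed Lewis acid AlBr3/AlMe3 (toluene/CH2Cl2, about 0 °C), a system established for 2-silyloxydienes and 3-methylcyclohex-2-enone. This should give the racemic cis adduct, that is 7 together with its enantiomer (5R,10S)-8,11-(di-tert-butylsilanediyldioxy)-15-noreudesm-7-en-4-one F1. DBU epimerisation as in step 5 should give the racemic trans ketone, that is 8 together with its enantiomer (5S,10S)-8,11-(di-tert-butylsilanediyldioxy)-15-noreudesm-7-en-4-one F2. Preparative chromatography on a chiral stationary phase (cellulose tris(3,5-dimethylphenylcarbamate)) then separates the enantiomers, and the fallback comes back to the route at 8.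

Step 8. Transfer of the hindered di-tert-butylsilyl enol ether to palladium may be slow, protodesilylation may compete, and the C3=C4 alkene may migrate into conjugation if the medium turns basic. The fallback sets out from 11 and dehydrogenates the ketone instead of oxidising the silyl enol ether. Buffered fluoride (Bu4NF, AcOH, THF) should cleave the silicon bridge to the saturated hydroxy ketone (5R,7R,10R)-11-hydroxyeudesm-3-en-8-one F3. IBX in DMSO at about 70 °C should then introduce the C6=C7 alkene; dehydrogenation towards C9 is impossible because C10 is quaternary. The fallback comes back to the route at 13.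

Step 12. Acylation of the hindered axial C3 hydroxyl next to the tertiary carbinol may be slow, and because the acid is α-quaternary the mixed anhydride may transfer its aroyl group instead. The fallback sets out from 18 and uses a more reactive acyl donor without a competing carbonyl. 1-Chloro-N,N,2-trimethylprop-1-en-1-amine in CH2Cl2 should convert the acid under neutral conditions into (2S,3R)-2,3-dimethyloxirane-2-carbonyl chloride F4. This is added to 14 with Et3N and DMAP in CH2Cl2 at 0 °C to rt, and the fallback comes back to the route at 20.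

Further compounds
F1 | step 4 | (5R,10S)-8,11-(di-tert-butylsilanediyldioxy)-15-noreudesm-7-en-4-one (enantiomer of 7) | C1CC[C@@]2(C)CC3=C(C[C@H]2C1=O)C(C)(C)O[Si](C(C)(C)C)(C(C)(C)C)O3
F2 | step 4 | (5S,10S)-8,11-(di-tert-butylsilanediyldioxy)-15-noreudesm-7-en-4-one (enantiomer of 8) | C1CC[C@@]2(C)CC3=C(C[C@@H]2C1=O)C(C)(C)O[Si](C(C)(C)C)(C(C)(C)C)O3
F3 | step 8 | (5R,7R,10R)-11-hydroxyeudesm-3-en-8-one | C1CC[C@]2(C)CC(=O)[C@@H](C(C)(C)O)C[C@H]2C(C)=1
F4 | step 12 | (2S,3R)-2,3-dimethyloxirane-2-carbonyl chloride | C[C@H]1O[C@]1(C)C(Cl)=O
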